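Atoms carry labdane numbers. Retrosynthetic cuts, in order: the malonate ester; C11–C12 (Wittig); C8–OH (hydration of a C8=C17 alkene); C8–C9 of ring B (enol ether adding to an alkyne); last C5–C10 of ring A.
What makes the last cut possible: C5 is a tertiary carbon next to C6 and bonded to the methyl-bearing quaternary C10, so with C6 as a lactone carbonyl, C5 as its alpha-carbon and the lactone carbinol C2 carrying a C1=C10 alkene, ring A (C5–C4–C3–C2–C1–C10) is the [3,3] product of a six-membered lactone enolate.
Forward: a prochiral 3,3-disubstituted glutarate (C4 with its CH3 and CH2OBn) is desymmetrised, acylated by a (Z)-alkenylzinc and reduced to the alkenyl δ-lactone; Ireland–Claisen ring contraction then gives the ring A cyclohexene acid.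
C6 is extended to a but-3-ynyl arm and C9 to a methyl enol ether; gold catalysis closes ring B as a trans-decalin with C8=C17 and the C11 aldehyde.
A Wittig reaction adds C12–C16, oxymercuration gives the C8 carbinol, Meldrum's acid gives the malonate, and one hydrogenation saturates the alkene and frees the C18 alcohol.
Stereochemistry: C4 from the enzymatic desymmetrisation, the lactone carbinol from CBS reduction, C10 and C5 by chirality transfer through the boat transition state with the (Z)-alkene, C9 in the chair-like ring-B closure, C8 by attack anti to the C10 methyl, C13 from dimethyl (R)-2-methylsuccinate.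

Key step: step 10

Assumption: the esterase is taken to hydrolyse the ester arm that leads to the (S)-acid; if it prefers the other arm, exchanging the roles of the two arms (acid esterified, ester saponified) restores the same series.

Step 1
Reactants: 1 ethyl 2-methylpent-4-enoate
Product: 2 ethyl 2-allyl-2-methylpent-4-enoate
Conditions: LiN(i-Pr)2, THF, −78 °C; allyl bromide, DMPU, −78 → 0 °C
Reagents that add atoms: allyl bromide, C=CCBr
Why: Ester enolate alkylation: the lithium enolate of the α-branched ester is alkylated by the reactive allyl bromide to the quaternary carbon (later C4), which stays achiral because it carries two allyl groups.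

Step 2
Reactants: 2 ethyl 2-allyl-2-methylpent-4-enoate
Product: 3 2-allyl-2-methylpent-4-en-1-ol
Conditions: LiAlH4, Et2O, 0 °C → rt
Reagents that add atoms: none
Why: LiAlH4 reduction of an ester to the primary (neopentyl) alcohol, with no stereocentre involved.

Step 3
Reactants: 3 2-allyl-2-methylpent-4-en-1-ol
Product: 4 4-(benzyloxymethyl)-4-methylhepta-1,6-diene
Conditions: NaH, benzyl bromide, Bu4NI (cat.), THF–DMF, 0 °C → rt
Reagents that add atoms: benzyl bromide, BrCc1ccccc1
Why: Williamson ether synthesis on the alkoxide, giving a benzyl ether that should last until the final hydrogenolysis.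

Step 4
Reactants: 4 4-(benzyloxymethyl)-4-methylhepta-1,6-diene
Product: 5 dimethyl 3-(benzyloxymethyl)-3-methylpentanedioate
Conditions: O3, NaOH (5 equiv), MeOH–CH2Cl2, −78 °C
Reagents that add atoms: ozone, [O-][O+]=O; methanol, CO
Why: Ozonolysis in methanolic NaOH (Marshall conditions) should turn each terminal alkene directly into a methyl ester with loss of one carbon and so give the prochiral 3,3-disubstituted glutarate, the alkenes being consumed well before ozone attacks the benzyl ether.

Step 5
Reactants: 5 dimethyl 3-(benzyloxymethyl)-3-methylpentanedioate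
Product: 6 (S)-3-(benzyloxymethyl)-5-methoxy-3-methyl-5-oxopentanoic acid
Conditions: pig liver esterase, phosphate buffer pH 7, DMSO (10%), 25 °C, NaOH (pH-stat); then HCl to pH 2
Reagents that add atoms: water, O
Why: Enzymatic desymmetrisation: the esterase should hydrolyse one enantiotopic ester arm of the prochiral glutarate and so set C4, and any minor enantiomer is removed later because it ends up in a separable lactone diastereomer at step 9.

Step 6
Reactants: 7 prop-2-yn-1-ol
Product: 8 (Z)-3-iodo-2-methylprop-2-en-1-ol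
Conditions: MeMgBr (2.5 equiv), CuI (10 mol%), THF, −10 °C → rt; then I2, −78 → 0 °C
Reagents that add atoms: methylmagnesium bromide, C[Mg]Br; iodine, II
Why: Copper-catalysed anti carbomagnesiation of the propargylic alkoxide (Duboudin reaction) should place methyl on C2 and magnesium on C3 inside a five-membered chelate, so that iodinolysis with retention gives the iodide with iodine cis to CH2OH.

Step 7
Reactants: 8 (Z)-3-iodo-2-methylprop-2-en-1-ol
Product: 9 (Z)-1-iodo-3-(4-methoxybenzyloxy)-2-methylprop-1-ene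
Conditions: NaH, 4-methoxybenzyl chloride, Bu4NI (cat.), DMF, 0 °C → rt
Reagents that add atoms: 4-methoxybenzyl chloride, COc1ccc(CCl)cc1
Why: Williamson ether synthesis; the vinyl iodide has no hydrogen on the neighbouring sp2 carbon and cannot eliminate under these conditions.

Step 8
Reactants: 6 (S)-3-(benzyloxymethyl)-5-methoxy-3-methyl-5-oxopentanoic acid; 9 (Z)-1-iodo-3-(4-methoxybenzyloxy)-2-methylprop-1-ene
Product: 13 methyl (S,Z)-3-(benzyloxymethyl)-8-(4-methoxybenzyloxy)-3,7-dimethyl-5-oxooct-6-enoate, via acid chloride 10 (not isolated), via alkenyllithium 11 (not isolated), via alkenylzinc chloride 12 (not isolated)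
Conditions: 6: (COCl)2, DMF (cat.), CH2Cl2, 0 °C; 9: t-BuLi (2 equiv), Et2O, −78 °C, then ZnCl2, THF; combine, Pd(PPh3)4 (5 mol%), THF, 0 °C → rt
Reagents that add atoms: none
Why: Negishi acylation: iodine–lithium exchange and transmetalation to zinc keep the (Z) geometry, and zerovalent palladium couples the alkenylzinc with the freshly made acid chloride without touching the methyl ester, which an alkenyllithium would attack.

Step 9
Reactants: 13 methyl (S,Z)-3-(benzyloxymethyl)-8-(4-methoxybenzyloxy)-3,7-dimethyl-5-oxooct-6-enoate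
Product: 15 (4S,6S)-4-(benzyloxymethyl)-6-[(Z)-3-(4-methoxybenzyloxy)-2-methylprop-1-enyl]-4-methyltetrahydropyran-2-one, via hydroxy ester 14 (not isolated)
Conditions: (R)-2-methyl-CBS-oxazaborolidine (20 mol%), catecholborane, toluene, −78 °C; then PPTS (cat.), toluene, 50 °C
Reagents that add atoms: none
Why: Corey–Bakshi–Shibata 1,2-reduction in which the β,β-disubstituted alkenyl group should act as the large substituent, so that the (R)-catalyst gives the (S)-carbinol, followed by acid-catalysed lactonisation favoured by the gem-disubstituted C4, the cis and trans lactones being separable so that errors of this step and of step 5 are purged.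

Step 10
Reactants: 15 (4S,6S)-4-(benzyloxymethyl)-6-[(Z)-3-(4-methoxybenzyloxy)-2-methylprop-1-enyl]-4-methyltetrahydropyran-2-one
Product: 18 (1R,2R,6S)-6-(benzyloxymethyl)-2-[(4-methoxybenzyloxy)methyl]-2,6-dimethylcyclohex-3-ene-1-carboxylic acid, via silyl ketene acetal 16 (not isolated), via silyl ester 17 (not isolated)
Conditions: LiN(i-Pr)2, t-BuMe2SiCl, HMPA–THF, −78 °C → rt; toluene, 105 °C; then 1 M HCl, THF
Reagents that add atoms: none
Why: LiN(i-Pr)2 removes a proton from the lactone α-CH2 (C5) and the silyl chloride traps the enolate on oxygen as the endocyclic silyl ketene acetal 16; on heating, a concerted [3,3] sigmatropic shift forms C5–C10 while C2–O1 breaks, giving silyl ester 17, which aqueous acid hydrolyses to 18. The closest known reaction type is the Ireland–Claisen rearrangement of alkenyl lactone silyl ketene acetals (lactone-to-carbocycle ring contraction). Ring A (C5–C4–C3–C2–C1–C10) closes as the six-membered carbocyclic face of a bicyclo[2.2.2]octane-like boat transition state in which C2 and C5 are the bridgeheads and C3–C4, O1–C6 and C1=C10 the three bridges; a chair is impossible because the two-atom C3–C4 tether links the ends of the two three-atom fragments. C10 is set by suprafacial chirality transfer from the (S)-carbinol C2 (C5 bonds to the alkene face from which O1 departs) together with the (Z)-alkene, which puts the C10 methyl cis and the CH2OPMB arm trans to the new carboxyl; C5 is set by the ring-fixed ketene acetal geometry (C4 cis to O1) within the same boat, and C4 is carried through unchanged. The step needs O-silylation to outrun C-silylation, self-condensation and ketene-forming fragmentation of the lactone enolate (secured by trapping at −78 °C), and it needs the boat to be reached despite the close contact between the C4 CH2OBn group and the C10 CH2OPMB arm (helped by the intramolecular, strongly exothermic exchange of a C–O for a C–C bond and the absence of a competing chair). C5 stays alpha to the carboxyl, and its required configuration (carboxyl cis to both methyl groups, trans to both CH2O arms) is also the less crowded one.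

Step 11
Reactants: 18 (1R,2R,6S)-6-(benzyloxymethyl)-2-[(4-methoxybenzyloxy)methyl]-2,6-dimethylcyclohex-3-ene-1-carboxylic acid
Product: 19 [(1R,2R,6S)-6-(benzyloxymethyl)-2-[(4-methoxybenzyloxy)methyl]-2,6-dimethylcyclohex-3-en-1-yl]methanol
Conditions: LiAlH4, THF, 0 °C → reflux
Reagents that add atoms: none
Why: LiAlH4 reduction of the hindered carboxylic acid to the primary alcohol, under which C5 cannot epimerise.

Step 12
Reactants: 19 [(1R,2R,6S)-6-(benzyloxymethyl)-2-[(4-methoxybenzyloxy)methyl]-2,6-dimethylcyclohex-3-en-1-yl]methanol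
Product: 20 (1R,2R,6S)-6-(benzyloxymethyl)-2-[(4-methoxybenzyloxy)methyl]-2,6-dimethylcyclohex-3-ene-1-carbaldehyde
Conditions: Dess–Martin periodinane, CH2Cl2, rt
Reagents that add atoms: none
Why: Dess–Martin oxidation under non-basic conditions should give the aldehyde without epimerising C5, whose formyl group already lies on the less crowded side, cis to both methyl groups.

Step 13
Reactants: 20 (1R,2R,6S)-6-(benzyloxymethyl)-2-[(4-methoxybenzyloxy)methyl]-2,6-dimethylcyclohex-3-ene-1-carbaldehyde
Product: 21 ethyl (E)-3-[(1R,2R,6S)-6-(benzyloxymethyl)-2-[(4-methoxybenzyloxy)methyl]-2,6-dimethylcyclohex-3-en-1-yl]prop-2-enoate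
Conditions: (EtO)2P(O)CH2CO2Et, NaH, THF, 0 → 50 °C
Reagents that add atoms: triethyl phosphonoacetate, CCOC(=O)CP(=O)(OCC)OCC
Why: Horner–Wadsworth–Emmons olefination: the small phosphonate anion should add even to this aldehyde flanked by two quaternary carbons and give the (E)-enoate, which brings in C7 and C8.

Step 14
Reactants: 21 ethyl (E)-3-[(1R,2R,6S)-6-(benzyloxymethyl)-2-[(4-methoxybenzyloxy)methyl]-2,6-dimethylcyclohex-3-en-1-yl]prop-2-enoate
Product: 22 ethyl 3-[2-(benzyloxymethyl)-6-[(4-methoxybenzyloxy)methyl]-2,6-dimethylcyclohexyl]propanoate (C4, C5, C10 placed as in 18)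
Conditions: H2 (1 atm), Pd/C, pyridine (0.5 equiv), EtOAc, rt
Reagents that add atoms: none
Why: Catalytic hydrogenation over Pd/C poisoned with pyridine should saturate the enoate and the ring alkene while the benzyl and 4-methoxybenzyl ethers stay, and no stereocentre is formed because C1, C2, C6 and C7 all become CH2.

Step 15
Reactants: 22 ethyl 3-[2-(benzyloxymethyl)-6-[(4-methoxybenzyloxy)methyl]-2,6-dimethylcyclohexyl]propanoate
Product: 24 1-(benzyloxymethyl)-2-(but-3-ynyl)-3-[(4-methoxybenzyloxy)methyl]-1,3-dimethylcyclohexane (C4, C5, C10 as in 18), via aldehyde 23 (not isolated)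
Conditions: i-Bu2AlH, CH2Cl2, −78 °C; then MeOH, K2CO3, dimethyl (1-diazo-2-oxopropyl)phosphonate, −78 °C → rt
Reagents that add atoms: dimethyl (1-diazo-2-oxopropyl)phosphonate, COP(=O)(OC)C(=[N+]=[N-])C(C)=O
Why: Partial reduction of the ester with i-Bu2AlH at −78 °C and Seyferth–Gilbert homologation with the Ohira–Bestmann reagent in the same flask should convert C8 into a terminal alkyne and add C17.

Step 16
Reactants: 24 1-(benzyloxymethyl)-2-(but-3-ynyl)-3-[(4-methoxybenzyloxy)methyl]-1,3-dimethylcyclohexane
Product: 25 [3-(benzyloxymethyl)-2-(but-3-ynyl)-1,3-dimethylcyclohexyl]methanol (C4, C5, C10 as in 18)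
Conditions: DDQ, CH2Cl2–pH 7 buffer, 0 °C
Reagents that add atoms: none
Why: Oxidative cleavage of the 4-methoxybenzyl ether with DDQ, which should leave the benzyl ether and the alkyne alone.

Step 17
Reactants: 25 [3-(benzyloxymethyl)-2-(but-3-ynyl)-1,3-dimethylcyclohexyl]methanol
Product: 26 3-(benzyloxymethyl)-2-(but-3-ynyl)-1,3-dimethylcyclohexane-1-carbaldehyde (C4, C5, C10 as in 18)
Conditions: Dess–Martin periodinane, CH2Cl2, rt
Reagents that add atoms: none
Why: Dess–Martin oxidation of the neopentyl alcohol to an aldehyde that has no α-hydrogen.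

Step 18
Reactants: 26 3-(benzyloxymethyl)-2-(but-3-ynyl)-1,3-dimethylcyclohexane-1-carbaldehyde
Product: 27 1-(benzyloxymethyl)-2-(but-3-ynyl)-3-(2-methoxyvinyl)-1,3-dimethylcyclohexane (E/Z mixture; C4, C5, C10 as in 18)
Conditions: Ph3P(CH2OMe)Cl, KN(SiMe3)2, THF, 0 °C → rt
Reagents that add atoms: (methoxymethyl)triphenylphosphonium chloride, COC[P+](c1ccccc1)(c1ccccc1)c1ccccc1.[Cl-]
Why: Wittig reaction with methoxymethylenetriphenylphosphorane, a one-carbon homologation that tolerates neopentyl aldehydes and makes C11 the oxygen-bearing carbon of the enol ether, whose E/Z ratio does not matter.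

Step 19
Reactants: 27 1-(benzyloxymethyl)-2-(but-3-ynyl)-3-(2-methoxyvinyl)-1,3-dimethylcyclohexane
Product: 29 18-benzyloxy-12,13,14,15,16-pentanorlabd-8(17)-en-11-al (trans-decalin, C9 formyl equatorial; C4, C5, C9, C10 placed as in the target), via dimethyl acetal 28 (not isolated)
Conditions: Ph3PAuCl (5 mol%), AgSbF6 (5 mol%), CH2Cl2–MeOH (10:1), rt; then oxalic acid, THF–H2O, rt
Reagents that add atoms: water, O
Why: Gold-catalysed 6-exo-dig carbocyclisation of an enol ether onto a terminal alkyne (Conia-ene type): the cationic gold complex activates C8, C9 attacks anti to gold through a chair with both ring A arms equatorial, which should give the trans-decalin with C11 equatorial (C9–H anti to the C10 methyl), protodeauration leaves the C8=C17 methylene, and the acetal is hydrolysed before isolation.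

Step 20
Reactants: 30 dimethyl (R)-2-methylsuccinate
Product: 31 (R)-2-methylbutane-1,4-diol
Conditions: LiAlH4, THF, 0 °C → rt
Reagents that add atoms: none
Why: LiAlH4 reduction of both esters to the diol, which leaves the methyl-bearing stereocentre untouched.

Step 21
Reactants: 31 (R)-2-methylbutane-1,4-diol
Product: 32 (R)-4-(tert-butyldiphenylsilyloxy)-2-methylbutan-1-ol
Conditions: t-BuPh2SiCl (1.0 equiv), imidazole, CH2Cl2, −20 °C
Reagents that add atoms: tert-butyl(chloro)diphenylsilane, CC(C)(C)[Si](Cl)(c1ccccc1)c1ccccc1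
Why: Sterically controlled monosilylation: the bulky silyl chloride should react first at the hydroxyl remote from the methyl branch, and the regioisomer and bis-silyl ether are removed by chromatography.

Step 22
Reactants: 32 (R)-4-(tert-butyldiphenylsilyloxy)-2-methylbutan-1-ol
Product: 33 (R)-tert-butyl(4-iodo-3-methylbutoxy)diphenylsilane
Conditions: I2, PPh3, imidazole, CH2Cl2, 0 °C → rt
Reagents that add atoms: iodine, II
Why: Appel-type iodination (PPh3, I2, imidazole) of the primary alcohol by SN2 displacement at a carbon that is not stereogenic.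

Step 23
Reactants: 33 (R)-tert-butyl(4-iodo-3-methylbutoxy)diphenylsilane
Product: 34 [(R)-4-(tert-butyldiphenylsilyloxy)-2-methylbutyl]triphenylphosphonium iodide
Conditions: PPh3, MeCN, 85 °C
Reagents that add atoms: triphenylphosphine, c1ccc(cc1)P(c1ccccc1)c1ccccc1
Why: SN2 quaternisation of PPh3 by the β-branched primary iodide, a slow but standard reaction for iodides of this type on heating.

Step 24
Reactants: 29 18-benzyloxy-12,13,14,15,16-pentanorlabd-8(17)-en-11-al; 34 [(R)-4-(tert-butyldiphenylsilyloxy)-2-methylbutyl]triphenylphosphonium iodide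
Product: 36 18-benzyloxy-15-(tert-butyldiphenylsilyloxy)labda-8(17),11(Z)-diene (C4, C5, C9, C10, C13 placed as in the target), via ylide 35 (not isolated)
Conditions: 34, NaN(SiMe3)2, THF, 0 °C; then 29, −78 °C → rt
Reagents that add atoms: none
Why: Wittig olefination with a salt-free non-stabilised ylide added cold, so that carbonyl addition outruns enolisation of the β,γ-unsaturated aldehyde, joins C11 to C12 and brings in C13 with the configuration of the methylsuccinate, the mainly (Z) alkene geometry being erased in step 28.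

Step 25
Reactants: 36 18-benzyloxy-15-(tert-butyldiphenylsilyloxy)labda-8(17),11(Z)-diene
Product: 38 18-benzyloxy-15-(tert-butyldiphenylsilyloxy)labd-11(Z)-en-8-ol (8-OH equatorial, anti to the C10 methyl; other centres as in the target), via organomercurial 37 (not isolated)
Conditions: Hg(OAc)2, THF–H2O (1:1), rt; then NaBH4, 3 M NaOH, 0 °C
Reagents that add atoms: water, O
Why: Oxymercuration–demercuration: the exocyclic 1,1-disubstituted alkene should react much faster than the 1,2-disubstituted C11=C12 alkene, water adds at tertiary C8 (Markovnikov) from the equatorial side anti to the axial C10 methyl to give the equatorial hydroxyl and axial methyl, and NaBH4 then replaces mercury by hydrogen.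

Step 26
Reactants: 38 18-benzyloxy-15-(tert-butyldiphenylsilyloxy)labd-11(Z)-en-8-ol
Product: 39 18-benzyloxylabd-11(Z)-ene-8,15-diol (centres as in the target)
Conditions: Bu4NF, THF, rt
Reagents that add atoms: none
Why: Fluoride-induced cleavage of the silyl ether frees only the primary C15 hydroxyl.

Step 27
Reactants: 39 18-benzyloxylabd-11(Z)-ene-8,15-diol; 40 Meldrum's acid
Product: 41 18-benzyloxy-8-hydroxylabd-11(Z)-en-15-yl hydrogen malonate (centres as in the target)
Conditions: toluene, 90 °C
Reagents that add atoms: none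
Why: Acylation of the primary alcohol by ring opening of Meldrum's acid with loss of acetone should give the malonic half ester, the tertiary C8 hydroxyl being too hindered to react.

Step 28
Reactants: 41 18-benzyloxy-8-hydroxylabd-11(Z)-en-15-yl hydrogen malonate
Product: 42 (4S,5S,8S,9S,10R,13S)-8,18-dihydroxylabdan-15-yl hydrogen malonate (CNP0324566.1)
Conditions: H2 (1 atm), Pd/C, EtOAc–EtOH, rt
Reagents that add atoms: none
Why: Catalytic hydrogenation over Pd/C should saturate the C11=C12 alkene and cleave the benzyl ether by hydrogenolysis in one operation without forming or disturbing a stereocentre, which gives the target.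

Compound list
1 | ethyl 2-methylpent-4-enoate (racemic) | CCOC(=O)C(C)CC=C | starting material
2 | ethyl 2-allyl-2-methylpent-4-enoate | CCOC(=O)C(C)(CC=C)CC=C | intermediate
3 | 2-allyl-2-methylpent-4-en-1-ol | OCC(C)(CC=C)CC=C | intermediate
4 | 4-(benzyloxymethyl)-4-methylhepta-1,6-diene | C=CCC(C)(CC=C)COCc1ccccc1 | intermediate
5 | dimethyl 3-(benzyloxymethyl)-3-methylpentanedioate | COC(=O)CC(C)(COCc1ccccc1)CC(=O)OC | intermediate
6 | (S)-3-(benzyloxymethyl)-5-methoxy-3-methyl-5-oxopentanoic acid | OC(=O)C[C@](C)(COCc1ccccc1)CC(=O)OC | intermediate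
7 | prop-2-yn-1-ol | C#CCO | starting material
8 | (Z)-3-iodo-2-methylprop-2-en-1-ol | I/C=C(/C)CO | intermediate
9 | (Z)-1-iodo-3-(4-methoxybenzyloxy)-2-methylprop-1-ene | I/C=C(/C)COCc1ccc(OC)cc1 | intermediate
10 | methyl (R)-3-(benzyloxymethyl)-5-chloro-3-methyl-5-oxopentanoate | COC(=O)C[C@@](C)(COCc1ccccc1)CC(Cl)=O | intermediate
11 | (Z)-[3-(4-methoxybenzyloxy)-2-methylprop-1-enyl]lithium | [Li]/C=C(/C)COCc1ccc(OC)cc1 | intermediate
12 | (Z)-[3-(4-methoxybenzyloxy)-2-methylprop-1-enyl]zinc chloride | Cl[Zn]/C=C(/C)COCc1ccc(OC)cc1 | intermediate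
13 | methyl (S,Z)-3-(benzyloxymethyl)-8-(4-methoxybenzyloxy)-3,7-dimethyl-5-oxooct-6-enoate | COC(=O)C[C@@](C)(COCc1ccccc1)CC(=O)/C=C(/C)COCc1ccc(OC)cc1 | intermediate
14 | methyl (3S,5S,Z)-3-(benzyloxymethyl)-5-hydroxy-8-(4-methoxybenzyloxy)-3,7-dimethyloct-6-enoate | COC(=O)C[C@@](C)(COCc1ccccc1)C[C@H](O)/C=C(/C)COCc1ccc(OC)cc1 | intermediate
15 | (4S,6S)-4-(benzyloxymethyl)-6-[(Z)-3-(4-methoxybenzyloxy)-2-methylprop-1-enyl]-4-methyltetrahydropyran-2-one | O=C1C[C@@](C)(COCc2ccccc2)C[C@@H](/C=C(/C)COCc2ccc(OC)cc2)O1 | intermediate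
16 | (2S,4S)-4-(benzyloxymethyl)-6-(tert-butyldimethylsilyloxy)-2-[(Z)-3-(4-methoxybenzyloxy)-2-methylprop-1-enyl]-4-methyl-3,4-dihydro-2H-pyran | CC(C)(C)[Si](C)(C)OC1=C[C@@](C)(COCc2ccccc2)C[C@@H](/C=C(/C)COCc2ccc(OC)cc2)O1 | intermediate
17 | tert-butyldimethylsilyl ester of acid 18 | COc1ccc(COC[C@]2(C)C=CC[C@](C)(COCc3ccccc3)[C@H]2C(=O)O[Si](C)(C)C(C)(C)C)cc1 | intermediate
18 | (1R,2R,6S)-6-(benzyloxymethyl)-2-[(4-methoxybenzyloxy)methyl]-2,6-dimethylcyclohex-3-ene-1-carboxylic acid (carboxyl cis to both methyl groups) | COc1ccc(COC[C@]2(C)C=CC[C@](C)(COCc3ccccc3)[C@H]2C(=O)O)cc1 | intermediate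
19 | [(1R,2R,6S)-6-(benzyloxymethyl)-2-[(4-methoxybenzyloxy)methyl]-2,6-dimethylcyclohex-3-en-1-yl]methanol | COc1ccc(COC[C@]2(C)C=CC[C@](C)(COCc3ccccc3)[C@H]2CO)cc1 | intermediate
20 | (1R,2R,6S)-6-(benzyloxymethyl)-2-[(4-methoxybenzyloxy)methyl]-2,6-dimethylcyclohex-3-ene-1-carbaldehyde | COc1ccc(COC[C@]2(C)C=CC[C@](C)(COCc3ccccc3)[C@H]2C=O)cc1 | intermediate
21 | ethyl (E)-3-[(1R,2R,6S)-6-(benzyloxymethyl)-2-[(4-methoxybenzyloxy)methyl]-2,6-dimethylcyclohex-3-en-1-yl]prop-2-enoate | COc1ccc(COC[C@]2(C)C=CC[C@](C)(COCc3ccccc3)[C@H]2/C=C/C(=O)OCC)cc1 | intermediate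
22 | ethyl 3-[2-(benzyloxymethyl)-6-[(4-methoxybenzyloxy)methyl]-2,6-dimethylcyclohexyl]propanoate (ring centres as in 18) | COc1ccc(COC[C@]2(C)CCC[C@](C)(COCc3ccccc3)[C@H]2CCC(=O)OCC)cc1 | intermediate
23 | 3-[2-(benzyloxymethyl)-6-[(4-methoxybenzyloxy)methyl]-2,6-dimethylcyclohexyl]propanal (ring centres as in 18) | COc1ccc(COC[C@]2(C)CCC[C@](C)(COCc3ccccc3)[C@H]2CCC=O)cc1 | intermediate
24 | 1-(benzyloxymethyl)-2-(but-3-ynyl)-3-[(4-methoxybenzyloxy)methyl]-1,3-dimethylcyclohexane (ring centres as in 18) | COc1ccc(COC[C@]2(C)CCC[C@](C)(COCc3ccccc3)[C@H]2CCC#C)cc1 | intermediate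
25 | [3-(benzyloxymethyl)-2-(but-3-ynyl)-1,3-dimethylcyclohexyl]methanol (ring centres as in 18) | OC[C@]1(C)CCC[C@](C)(COCc2ccccc2)[C@H]1CCC#C | intermediate
26 | 3-(benzyloxymethyl)-2-(but-3-ynyl)-1,3-dimethylcyclohexane-1-carbaldehyde (ring centres as in 18) | O=C[C@]1(C)CCC[C@](C)(COCc2ccccc2)[C@H]1CCC#C | intermediate
27 | 1-(benzyloxymethyl)-2-(but-3-ynyl)-3-(2-methoxyvinyl)-1,3-dimethylcyclohexane (E/Z mixture, ring centres as in 18) | COC=C[C@]1(C)CCC[C@](C)(COCc2ccccc2)[C@H]1CCC#C | intermediate
28 | dimethyl acetal of aldehyde 29 | COC(OC)[C@H]1[C@]2(C)CCC[C@](C)(COCc3ccccc3)[C@H]2CCC1=C | intermediate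
29 | 18-benzyloxy-12,13,14,15,16-pentanorlabd-8(17)-en-11-al (trans-decalin, equatorial C9 formyl; C4, C5, C9, C10 as in the target) | O=C[C@H]1[C@]2(C)CCC[C@](C)(COCc3ccccc3)[C@H]2CCC1=C | intermediate
30 | dimethyl (R)-2-methylsuccinate | C[C@H](CC(=O)OC)C(=O)OC | starting material
31 | (R)-2-methylbutane-1,4-diol | C[C@H](CCO)CO | intermediate
32 | (R)-4-(tert-butyldiphenylsilyloxy)-2-methylbutan-1-ol | C[C@H](CCO[Si](c1ccccc1)(c1ccccc1)C(C)(C)C)CO | intermediate
33 | (R)-tert-butyl(4-iodo-3-methylbutoxy)diphenylsilane | C[C@H](CCO[Si](c1ccccc1)(c1ccccc1)C(C)(C)C)CI | intermediate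
34 | [(R)-4-(tert-butyldiphenylsilyloxy)-2-methylbutyl]triphenylphosphonium iodide | C[C@H](CCO[Si](c1ccccc1)(c1ccccc1)C(C)(C)C)C[P+](c1ccccc1)(c1ccccc1)c1ccccc1.[I-] | intermediate
35 | [(R)-4-(tert-butyldiphenylsilyloxy)-2-methylbutylidene]triphenylphosphorane | C[C@H](CCO[Si](c1ccccc1)(c1ccccc1)C(C)(C)C)C=P(c1ccccc1)(c1ccccc1)c1ccccc1 | intermediate
36 | 18-benzyloxy-15-(tert-butyldiphenylsilyloxy)labda-8(17),11(Z)-diene (centres as in the target) | C[C@H](CCO[Si](c1ccccc1)(c1ccccc1)C(C)(C)C)/C=C\[C@H]1[C@]2(C)CCC[C@](C)(COCc3ccccc3)[C@H]2CCC1=C | intermediate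
37 | 17-(acetoxymercurio)-18-benzyloxy-15-(tert-butyldiphenylsilyloxy)labd-11(Z)-en-8-ol | C[C@H](CCO[Si](c1ccccc1)(c1ccccc1)C(C)(C)C)/C=C\[C@H]1[C@]2(C)CCC[C@](C)(COCc3ccccc3)[C@H]2CC[C@@]1(O)C[Hg]OC(C)=O | intermediate
38 | 18-benzyloxy-15-(tert-butyldiphenylsilyloxy)labd-11(Z)-en-8-ol (8-OH anti to the C10 methyl) | C[C@H](CCO[Si](c1ccccc1)(c1ccccc1)C(C)(C)C)/C=C\[C@H]1[C@]2(C)CCC[C@](C)(COCc3ccccc3)[C@H]2CC[C@]1(C)O | intermediate
39 | 18-benzyloxylabd-11(Z)-ene-8,15-diol (centres as in the target) | C[C@H](CCO)/C=C\[C@H]1[C@]2(C)CCC[C@](C)(COCc3ccccc3)[C@H]2CC[C@]1(C)O | intermediate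
40 | Meldrum's acid (2,2-dimethyl-1,3-dioxane-4,6-dione) | CC1(C)OC(=O)CC(=O)O1 | starting material
41 | 18-benzyloxy-8-hydroxylabd-11(Z)-en-15-yl hydrogen malonate (centres as in the target) | C[C@H](CCOC(=O)CC(=O)O)/C=C\[C@H]1[C@]2(C)CCC[C@](C)(COCc3ccccc3)[C@H]2CC[C@]1(C)O | intermediate
42 | (4S,5S,8S,9S,10R,13S)-8,18-dihydroxylabdan-15-yl hydrogen malonate (CNP0324566.1) | C[C@H](CCOC(=O)CC(=O)O)CC[C@H]1[C@]2(C)CCC[C@](C)(CO)[C@H]2CC[C@]1(C)O | target

Total step count: 28. Longest linear sequence: 22 steps (steps 1–5, 8–19 and 24–28, from 1 to 42).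

Steps most likely to fail

Step 10, the ring contraction. The lactone enolate may fragment or be silylated on carbon before the ketene acetal forms, and the sigmatropic shift may be too slow through the crowded boat in which the C4 CH2OBn group faces the C10 CH2OPMB arm. The fallback makes the same C5–C10 bond by an open-chain Ireland–Claisen rearrangement through a chair and closes ring A afterwards by metathesis. It sets out from half ester 6 (through its chloride 10) and iodide 9 (through lithium reagent 11) and rejoins the route at acid 18. Chloride 10 would be reduced with LiAlH(O-t-Bu)3 at −78 °C to methyl (S)-3-(benzyloxymethyl)-3-methyl-5-oxopentanoate F1, methylenated with Ph3P=CH2 to methyl (S)-3-(benzyloxymethyl)-3-methylhex-5-enoate F2 and saponified with LiOH to (S)-3-(benzyloxymethyl)-3-methylhex-5-enoic acid F3. Lithium reagent 11 would be acylated with N-methoxy-N-methylacetamide to (Z)-5-(4-methoxybenzyloxy)-4-methylpent-3-en-2-one F4 and reduced with (S)-2-methyl-CBS-oxazaborolidine and catecholborane to (R,Z)-5-(4-methoxybenzyloxy)-4-methylpent-3-en-2-ol F5. DCC/DMAP coupling of the two would give (R,Z)-5-(4-methoxybenzyloxy)-4-methylpent-3-en-2-yl (S)-3-(benzyloxymethyl)-3-methylhex-5-enoate F6. LiN(i-Pr)2 in THF–HMPA with Me3SiCl would give the trimethylsilyl ketene acetal F7, with C4 cis to the silyloxy group. On warming this should rearrange through a chair with the carbinol methyl equatorial to the trimethylsilyl ester F8, and hydrolysis would give the (E)-diene acid F9, which has the C4, C5 and C10 configurations of 18. Ring-closing metathesis with the second-generation Grubbs catalyst would then join C1 to C2 with loss of propene and give 18.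

Step 19, the gold-catalysed closure of ring B. The alkyne may be hydrated or the enol ether hydrolysed before the carbon–carbon bond forms, and attack by the neopentyl carbon C9 may be too slow. The fallback closes the same bond by a tin-hydride radical cyclisation; it sets out from enol ether 27 and rejoins at aldehyde 29. Aqueous oxalic acid would hydrolyse 27 to 2-[3-(benzyloxymethyl)-2-(but-3-ynyl)-1,3-dimethylcyclohexyl]acetaldehyde F10, and t-BuMe2SiOTf/Et3N would convert this into its tert-butyldimethylsilyl enol ether F11. With Bu3SnH and AIBN in benzene at 80 °C a stannyl radical should add to the alkyne terminus and the C8 vinyl radical close 6-exo onto C9, giving the bicyclic vinylstannane silyl ether F12. TsOH·H2O in CH2Cl2–MeOH would remove tin and silicon to give 18-benzyloxy-12,13,14,15,16-pentanorlabd-8(17)-en-11-ol F13, and Dess–Martin oxidation would give 29.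

Step 5, the enzymatic desymmetrisation. The esterase may discriminate the two ester arms poorly or turn the hindered diester over slowly. The fallback desymmetrises the cyclic anhydride with a chiral base instead; it sets out from diester 5 and rejoins at half ester 6. LiOH would give 3-(benzyloxymethyl)-3-methylpentanedioic acid F14 and Ac2O its cyclic anhydride 4-(benzyloxymethyl)-4-methyldihydropyran-2,6-dione F15. Methanolysis at −20 °C with the cinchona alkaloid catalyst (DHQD)2AQN, or its quasi-enantiomer (DHQ)2AQN should the other sense be needed, would then give 6.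

Further compounds
F1 | step 10 | methyl (S)-3-(benzyloxymethyl)-3-methyl-5-oxopentanoate | COC(=O)C[C@@](C)(COCc1ccccc1)CC=O
F2 | step 10 | methyl (S)-3-(benzyloxymethyl)-3-methylhex-5-enoate | COC(=O)C[C@@](C)(COCc1ccccc1)CC=C
F3 | step 10 | (S)-3-(benzyloxymethyl)-3-methylhex-5-enoic acid | OC(=O)C[C@@](C)(COCc1ccccc1)CC=C
F4 | step 10 | (Z)-5-(4-methoxybenzyloxy)-4-methylpent-3-en-2-one | CC(=O)/C=C(/C)COCc1ccc(OC)cc1
F5 | step 10 | (R,Z)-5-(4-methoxybenzyloxy)-4-methylpent-3-en-2-ol | C[C@@H](O)/C=C(/C)COCc1ccc(OC)cc1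
F6 | step 10 | (R,Z)-5-(4-methoxybenzyloxy)-4-methylpent-3-en-2-yl (S)-3-(benzyloxymethyl)-3-methylhex-5-enoate | C=CC[C@](C)(COCc1ccccc1)CC(=O)O[C@H](C)/C=C(/C)COCc1ccc(OC)cc1
F7 | step 10 | trimethylsilyl ketene acetal of F6 (C4 cis to the silyloxy group) | C=CC[C@](C)(COCc1ccccc1)/C=C(\O[Si](C)(C)C)O[C@H](C)/C=C(/C)COCc1ccc(OC)cc1
F8 | step 10 | trimethylsilyl ester of F9 | COc1ccc(COC[C@](C)(/C=C/C)[C@H](C(=O)O[Si](C)(C)C)[C@@](C)(COCc2ccccc2)CC=C)cc1
F9 | step 10 | (E)-2-[1-(benzyloxy)-2-methylpent-4-en-2-yl]-3-[(4-methoxybenzyloxy)methyl]-3-methylhex-4-enoic acid (C4, C5, C10 as in 18) | COc1ccc(COC[C@](C)(/C=C/C)[C@H](C(=O)O)[C@@](C)(COCc2ccccc2)CC=C)cc1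
F10 | step 19 | 2-[3-(benzyloxymethyl)-2-(but-3-ynyl)-1,3-dimethylcyclohexyl]acetaldehyde (ring centres as in 18) | O=CC[C@]1(C)CCC[C@](C)(COCc2ccccc2)[C@H]1CCC#C
F11 | step 19 | tert-butyldimethylsilyl enol ether of F10 (E/Z mixture) | CC(C)(C)[Si](C)(C)OC=C[C@]1(C)CCC[C@](C)(COCc2ccccc2)[C@H]1CCC#C
F12 | step 19 | 18-benzyloxy-11-(tert-butyldimethylsilyloxy)-17-(tributylstannyl)-12,13,14,15,16-pentanorlabd-8(17)-ene | CC(C)(C)[Si](C)(C)OC[C@H]1[C@]2(C)CCC[C@](C)(COCc3ccccc3)[C@H]2CCC1=C[Sn](CCCC)(CCCC)CCCC
F13 | step 19 | 18-benzyloxy-12,13,14,15,16-pentanorlabd-8(17)-en-11-ol | OC[C@H]1[C@]2(C)CCC[C@](C)(COCc3ccccc3)[C@H]2CCC1=C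
F14 | step 5 | 3-(benzyloxymethyl)-3-methylpentanedioic acid | OC(=O)CC(C)(COCc1ccccc1)CC(=O)O
F15 | step 5 | 4-(benzyloxymethyl)-4-methyldihydropyran-2,6-dione | O=C1CC(C)(COCc2ccccc2)CC(=O)O1
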